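**Plan**

- Retrosynthesis cuts first the C1'–C7' aryl–CH2 bond (Negishi), giving a ring B/ring C aryl bromide and a ring A 2,3-dimethylbutyl iodide. It then cuts C7''–C8'' (aldol) in the bromide and C1–C7 (Negishi) in the iodide.
- Enabling feature: C7'' carries OH and ring C, and C8'' carries the ring B ether oxygen and the C9'' methyl, in an anti (erythro) array. This is the retron of an aldol between the ring C aldehyde and a ring B aryloxyacetate enolate whose carboxyl carbon becomes C9''.
- Forward, fragment 1: ring B phenol → aryloxythioacetate → Z ketene silyl thioacetal → asymmetric Mukaiyama aldol with O-benzylvanillin → thioester reduced to the C9'' methyl → silyl ether.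
- Forward, fragment 2: meso-2,3-dimethylsuccinic anhydride → hemiester → cis-lactone → iodo ester → Negishi coupling with the ring A bromide → alkyl iodide. The fragments are then joined (C7'–C1') and deprotected; no ring is formed anywhere, the chain is joined C7''–C8'', then C7–C1, then C7'–C1'.
- Stereochemistry: C7''/C8'' come from the chiral tin–diamine promoter and the Z enolate geometry. C8/C8' are relative from the meso diacid and absolute from alkaloid-catalysed methanolysis of its anhydride, which decides which carboxyl carbon becomes C7.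

Key step: step 4

Assumption 1: the (R)-diamine (made from D-proline by N-acetylation, piperidine amide formation and LiAlH4 reduction) is chosen because, in the benzyloxy series, the (S)-diamine leads to (2R,3R) anti adducts of aromatic aldehydes; if the sense proved opposite, the (S)-diamine would be used.

Assumption 2: the quinidine-derived catalyst (DHQD)2AQN is taken to open the cis-anhydride to the (2R,3S) hemiester, as quinidine-type catalysts do with related cis-disubstituted succinic anhydrides; the sign of rotation of the known cis-lactone made from it checks this before material is committed.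

**Route**

Step 1
Reactants: 1 bromoacetyl bromide
Product: 2 S-ethyl 2-bromoethanethioate
Conditions: EtSH, pyridine, CH2Cl2, -20 to 0 °C
Reagents that add atoms: ethanethiol CCS
Why: Nucleophilic acyl substitution (thioesterification) at the acyl bromide is much faster than SN2 attack of the thiol at the alpha-bromide, and pyridine takes up HBr.

Step 2
Reactants: 3 4-bromo-2,6-dimethoxyphenol; 2 S-ethyl 2-bromoethanethioate
Product: 4 S-ethyl 2-(4-bromo-2,6-dimethoxyphenoxy)ethanethioate
Conditions: K2CO3, acetone, 25–40 °C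
Reagents that add atoms: none
Why: Williamson ether synthesis on a highly reactive alpha-halo carbonyl electrophile, under a mild carbonate base that leaves the thioester intact.

Step 3
Reactants: 4 S-ethyl 2-(4-bromo-2,6-dimethoxyphenoxy)ethanethioate
Product: 5 (Z)-{[2-(4-bromo-2,6-dimethoxyphenoxy)-1-(ethylsulfanyl)ethenyl]oxy}trimethylsilane
Conditions: LiN(iPr)2, Me3SiCl (internal quench), THF, -78 °C; pentane, filtration, used crude
Reagents that add atoms: chlorotrimethylsilane C[Si](C)(C)Cl
Why: Kinetic enolisation of the thioester with in situ O-silylation is the protocol that gives the Z ketene silyl thioacetal in the benzyloxy series, and the alpha-proton is far more acidic than any ring proton, so the aryl bromide should be untouched.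

Step 4
Reactants: 5 (Z)-{[2-(4-bromo-2,6-dimethoxyphenoxy)-1-(ethylsulfanyl)ethenyl]oxy}trimethylsilane; 6 4-(benzyloxy)-3-methoxybenzaldehyde
Product: 8 S-ethyl (2S,3S)-3-[4-(benzyloxy)-3-methoxyphenyl]-2-(4-bromo-2,6-dimethoxyphenoxy)-3-hydroxypropanethioate, via O-trimethylsilyl aldol adduct 7 (not isolated)
Conditions: Sn(OTf)2, (R)-1-ethyl-2-(piperidin-1-ylmethyl)pyrrolidine, Bu2Sn(OAc)2, CH2Cl2, -78 °C; aq. NaHCO3; then 1 M HCl, THF, 0 °C
Reagents that add atoms: none
Why: The divalent tin triflate–diamine complex binds and activates aldehyde 6, ketene silyl thioacetal 5 attacks it through an open transition state and silicon moves to the new alkoxide, with Bu2Sn(OAc)2 suppressing the achiral silyl-triflate-promoted background reaction. The closest known reaction is the asymmetric Mukaiyama aldol of (Z)-2-benzyloxy ketene silyl thioacetals with aromatic aldehydes, which gives anti diol derivatives. No ring is closed; only the C7''–C8'' bond forms. C7'' (C3) is set by the aldehyde face that the chiral diamine on tin leaves open, and C8'' (C2) is set relative to it by the Z geometry of 5 together with coordination of its alpha-ether oxygen to tin, which turns the usual syn preference into anti. The step needs anti over syn and the (2S,3S) enantiomer; the (R)-diamine supplies the latter, and the 2,6-dimethoxy substitution twists the ether oxygen out of conjugation with ring B and adds flanking methoxy donors, so it should bind tin about as well as a benzyl ether oxygen. The aldehyde cannot enolise, and the thioester, aryl bromide and benzyl ether are inert to the promoter.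

Step 5
Reactants: 8 S-ethyl (2S,3S)-3-[4-(benzyloxy)-3-methoxyphenyl]-2-(4-bromo-2,6-dimethoxyphenoxy)-3-hydroxypropanethioate
Product: 9 (1S,2R)-1-[4-(benzyloxy)-3-methoxyphenyl]-2-(4-bromo-2,6-dimethoxyphenoxy)propane-1,3-diol
Conditions: LiBH4, THF, MeOH (1 equiv), 0 °C to rt
Reagents that add atoms: none
Why: Hydride reduction of a thioester to the primary alcohol proceeds under conditions that spare aryl bromide and benzyl ether, and it removes the enolisable carbonyl next to C8''.

Step 6
Reactants: 9 (1S,2R)-1-[4-(benzyloxy)-3-methoxyphenyl]-2-(4-bromo-2,6-dimethoxyphenoxy)propane-1,3-diol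
Product: 10 (2R,3S)-3-[4-(benzyloxy)-3-methoxyphenyl]-2-(4-bromo-2,6-dimethoxyphenoxy)-3-hydroxypropyl 4-methylbenzenesulfonate
Conditions: TsCl (1.05 equiv), pyridine, CH2Cl2, 0 °C
Reagents that add atoms: 4-methylbenzenesulfonyl chloride Cc1ccc(cc1)S(Cl)(=O)=O
Why: Selective sulfonylation of the primary hydroxyl over the hindered secondary benzylic one is standard for 1,3-diols of this type.

Step 7
Reactants: 10 (2R,3S)-3-[4-(benzyloxy)-3-methoxyphenyl]-2-(4-bromo-2,6-dimethoxyphenoxy)-3-hydroxypropyl 4-methylbenzenesulfonate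
Product: 11 (1S,2R)-1-[4-(benzyloxy)-3-methoxyphenyl]-2-(4-bromo-2,6-dimethoxyphenoxy)propan-1-ol
Conditions: LiEt3BH (excess), THF, 0 °C to rt
Reagents that add atoms: none
Why: SN2 displacement of a primary tosylate by hydride, precedented for 1,3-diol monotosylates of 8-O-4' neolignan precursors, should outpace four-membered ring closure and leaves the aryl bromide alone.

Step 8
Reactants: 11 (1S,2R)-1-[4-(benzyloxy)-3-methoxyphenyl]-2-(4-bromo-2,6-dimethoxyphenoxy)propan-1-ol
Product: 12 {(1S,2R)-1-[4-(benzyloxy)-3-methoxyphenyl]-2-(4-bromo-2,6-dimethoxyphenoxy)propoxy}(tert-butyl)dimethylsilane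
Conditions: t-BuMe2SiCl, imidazole, DMF, rt
Reagents that add atoms: tert-butyl(chloro)dimethylsilane CC(C)(C)[Si](C)(C)Cl
Why: Silyl ether formation under non-acidic conditions removes the only acidic proton before the organozinc coupling without risk of ionising the electron-rich benzylic position.

Step 9
Reactants: 13 4-bromo-2-methoxyphenol
Product: 14 1-(benzyloxy)-4-bromo-2-methoxybenzene
Conditions: BnBr, K2CO3, DMF, rt
Reagents that add atoms: benzyl bromide BrCc1ccccc1
Why: Williamson benzylation of a phenol is routine.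

Step 10
Reactants: 15 meso-2,3-dimethylsuccinic acid
Product: 16 cis-3,4-dimethyloxolane-2,5-dione (meso, 3R,4S)
Conditions: AcCl, reflux; evaporation
Reagents that add atoms: none
Why: Cyclodehydration of the 1,4-diacid with acetyl chloride gives the cis anhydride with retention, since no base is present to epimerise it.

Step 11
Reactants: 16 cis-3,4-dimethyloxolane-2,5-dione
Product: 17 (2R,3S)-4-methoxy-2,3-dimethyl-4-oxobutanoic acid
Conditions: MeOH (10 equiv), (DHQD)2AQN (hydroquinidine anthraquinone-1,4-diyl diether, cat.), Et2O, -20 °C; acid wash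
Reagents that add atoms: methanol CO
Why: Alkaloid-catalysed enantioselective methanolysis (desymmetrisation of a meso anhydride) directs methanol to one enantiotopic carbonyl and thereby fixes the absolute configuration of the future C8 and C8', whose relative configuration comes from the meso acid.

Step 12
Reactants: 17 (2R,3S)-4-methoxy-2,3-dimethyl-4-oxobutanoic acid
Product: 19 (3S,4R)-3,4-dimethyloxolan-2-one, via hydroxy ester 18 (not isolated)
Conditions: BH3·SMe2, THF, -10 °C to rt; MeOH quench; TsOH (cat.), CH2Cl2, rt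
Reagents that add atoms: none
Why: Borane reduces the carboxylic acid chemoselectively beside the methyl ester, and the resulting gamma-hydroxy ester lactonises under acid catalysis without touching either stereocentre.

Step 13
Reactants: 19 (3S,4R)-3,4-dimethyloxolan-2-one
Product: 22 methyl (2S,3R)-4-iodo-2,3-dimethylbutanoate, via trimethylsilyl ester 20 (not isolated), via iodo acid 21 (not isolated)
Conditions: Me3SiCl, NaI, MeCN, 60 °C; then MeOH, rt
Reagents that add atoms: sodium iodide [Na+].[I-]; methanol CO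
Why: Iodotrimethylsilane made in the flask cleaves the lactone by SN2 attack of iodide at the O–CH2 carbon, and methanolysis with acid-catalysed Fischer esterification gives the ester under conditions that avoid relactonisation through a carboxylate.

Step 14
Reactants: 22 methyl (2S,3R)-4-iodo-2,3-dimethylbutanoate; 14 1-(benzyloxy)-4-bromo-2-methoxybenzene
Product: 24 methyl (2S,3S)-4-[4-(benzyloxy)-3-methoxyphenyl]-2,3-dimethylbutanoate, via alkylzinc iodide 23 (not isolated)
Conditions: Zn dust (activated), LiCl, THF, 40 °C; then 14, Pd(OAc)2 (cat.), SPhos (2-dicyclohexylphosphino-2',6'-dimethoxybiphenyl), THF, 25–50 °C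
Reagents that add atoms: none
Why: LiCl-promoted zinc insertion into a primary alkyl iodide tolerates the ester, and Negishi coupling of primary alkylzinc halides with aryl bromides under zerovalent palladium–SPhos catalysis is well established and does not involve the stereocentres.

Step 15
Reactants: 24 methyl (2S,3S)-4-[4-(benzyloxy)-3-methoxyphenyl]-2,3-dimethylbutanoate
Product: 25 (2S,3S)-4-[4-(benzyloxy)-3-methoxyphenyl]-2,3-dimethylbutan-1-ol
Conditions: LiAlH4, THF, 0 °C
Reagents that add atoms: none
Why: Ester reduction with LiAlH4 is fast at 0 °C, which leaves no time for epimerisation at the alpha-carbon and does not affect the benzyl ether.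

Step 16
Reactants: 25 (2S,3S)-4-[4-(benzyloxy)-3-methoxyphenyl]-2,3-dimethylbutan-1-ol
Product: 26 1-(benzyloxy)-4-[(2S,3S)-4-iodo-2,3-dimethylbutyl]-2-methoxybenzene
Conditions: I2, PPh3, imidazole, CH2Cl2, 0 °C to rt
Reagents that add atoms: iodine II
Why: Appel-type iodination of a primary alcohol is reliable and neutral.

Step 17
Reactants: 26 1-(benzyloxy)-4-[(2S,3S)-4-iodo-2,3-dimethylbutyl]-2-methoxybenzene; 12 {(1S,2R)-1-[4-(benzyloxy)-3-methoxyphenyl]-2-(4-bromo-2,6-dimethoxyphenoxy)propoxy}(tert-butyl)dimethylsilane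
Product: 28 {(1S,2R)-1-[4-(benzyloxy)-3-methoxyphenyl]-2-[4-{(2R,3S)-4-[4-(benzyloxy)-3-methoxyphenyl]-2,3-dimethylbutyl}-2,6-dimethoxyphenoxy]propoxy}(tert-butyl)dimethylsilane, via alkylzinc iodide 27 (not isolated)
Conditions: Zn dust (activated), LiCl, THF, 40 °C; then 12, Pd(OAc)2 (cat.), SPhos, THF, 50 °C
Reagents that add atoms: none
Why: Negishi sp3–sp2 coupling of a primary alkylzinc iodide with an aryl bromide whose two ortho positions are unsubstituted forms C7'–C1' in the presence of silyl and benzyl ethers and brings all four stereocentres together unchanged.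

Step 18
Reactants: 28 {(1S,2R)-1-[4-(benzyloxy)-3-methoxyphenyl]-2-[4-{(2R,3S)-4-[4-(benzyloxy)-3-methoxyphenyl]-2,3-dimethylbutyl}-2,6-dimethoxyphenoxy]propoxy}(tert-butyl)dimethylsilane
Product: 29 (1S,2R)-1-[4-(benzyloxy)-3-methoxyphenyl]-2-[4-{(2R,3S)-4-[4-(benzyloxy)-3-methoxyphenyl]-2,3-dimethylbutyl}-2,6-dimethoxyphenoxy]propan-1-ol
Conditions: Bu4NF, THF, 0 °C to rt
Reagents that add atoms: none
Why: Fluoride-mediated cleavage of the silyl ether is selective for silicon and leaves the benzyl ethers and the aryl alkyl ether intact.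

Step 19
Reactants: 29 (1S,2R)-1-[4-(benzyloxy)-3-methoxyphenyl]-2-[4-{(2R,3S)-4-[4-(benzyloxy)-3-methoxyphenyl]-2,3-dimethylbutyl}-2,6-dimethoxyphenoxy]propan-1-ol
Product: 30 (+)-(7''S,8S,8'R,8''R)-4,4''-dihydroxy-3,3',3'',5'-tetramethoxy-4',8''-oxy-8,8'-sesquineolignan-7''-ol
Conditions: H2 (1 atm), 10% Pd/C, EtOAc, rt
Reagents that add atoms: none
Why: Hydrogenolysis of aryl benzyl ethers over Pd/C in a neutral solvent is much faster than hydrogenolysis of the secondary benzylic alcohol and is the usual last step for phenolic 8-O-4' ethers.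

**Compound list**

1 | bromoacetyl bromide | BrCC(Br)=O | starting material
2 | S-ethyl 2-bromoethanethioate | CCSC(=O)CBr | intermediate
3 | 4-bromo-2,6-dimethoxyphenol | COc1cc(Br)cc(OC)c1O | starting material
4 | S-ethyl 2-(4-bromo-2,6-dimethoxyphenoxy)ethanethioate | COc1cc(Br)cc(OC)c1OCC(=O)SCC | intermediate
5 | (Z)-{[2-(4-bromo-2,6-dimethoxyphenoxy)-1-(ethylsulfanyl)ethenyl]oxy}trimethylsilane | COc1cc(Br)cc(OC)c1O/C=C(\SCC)O[Si](C)(C)C | intermediate
6 | 4-(benzyloxy)-3-methoxybenzaldehyde | COc1cc(C=O)ccc1OCc1ccccc1 | starting material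
7 | S-ethyl (2S,3S)-3-[4-(benzyloxy)-3-methoxyphenyl]-2-(4-bromo-2,6-dimethoxyphenoxy)-3-[(trimethylsilyl)oxy]propanethioate | COc1cc(Br)cc(OC)c1O[C@H](C(=O)SCC)[C@@H](O[Si](C)(C)C)c1ccc(OCc2ccccc2)c(OC)c1 | intermediate
8 | S-ethyl (2S,3S)-3-[4-(benzyloxy)-3-methoxyphenyl]-2-(4-bromo-2,6-dimethoxyphenoxy)-3-hydroxypropanethioate | COc1cc(Br)cc(OC)c1O[C@H](C(=O)SCC)[C@@H](O)c1ccc(OCc2ccccc2)c(OC)c1 | intermediate
9 | (1S,2R)-1-[4-(benzyloxy)-3-methoxyphenyl]-2-(4-bromo-2,6-dimethoxyphenoxy)propane-1,3-diol | COc1cc(Br)cc(OC)c1O[C@H](CO)[C@@H](O)c1ccc(OCc2ccccc2)c(OC)c1 | intermediate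
10 | (2R,3S)-3-[4-(benzyloxy)-3-methoxyphenyl]-2-(4-bromo-2,6-dimethoxyphenoxy)-3-hydroxypropyl 4-methylbenzenesulfonate | COc1cc(Br)cc(OC)c1O[C@H](COS(=O)(=O)c1ccc(C)cc1)[C@@H](O)c1ccc(OCc2ccccc2)c(OC)c1 | intermediate
11 | (1S,2R)-1-[4-(benzyloxy)-3-methoxyphenyl]-2-(4-bromo-2,6-dimethoxyphenoxy)propan-1-ol | COc1cc(Br)cc(OC)c1O[C@H](C)[C@@H](O)c1ccc(OCc2ccccc2)c(OC)c1 | intermediate
12 | {(1S,2R)-1-[4-(benzyloxy)-3-methoxyphenyl]-2-(4-bromo-2,6-dimethoxyphenoxy)propoxy}(tert-butyl)dimethylsilane | COc1cc(Br)cc(OC)c1O[C@H](C)[C@@H](O[Si](C)(C)C(C)(C)C)c1ccc(OCc2ccccc2)c(OC)c1 | intermediate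
13 | 4-bromo-2-methoxyphenol | COc1cc(Br)ccc1O | starting material
14 | 1-(benzyloxy)-4-bromo-2-methoxybenzene | COc1cc(Br)ccc1OCc1ccccc1 | intermediate
15 | meso-2,3-dimethylsuccinic acid | OC(=O)[C@H](C)[C@H](C)C(O)=O | starting material
16 | cis-3,4-dimethyloxolane-2,5-dione (meso, 3R,4S) | O=C1[C@H](C)[C@H](C)C(=O)O1 | intermediate
17 | (2R,3S)-4-methoxy-2,3-dimethyl-4-oxobutanoic acid | OC(=O)[C@H](C)[C@H](C)C(=O)OC | intermediate
18 | methyl (2S,3R)-4-hydroxy-2,3-dimethylbutanoate | OC[C@H](C)[C@H](C)C(=O)OC | intermediate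
19 | (3S,4R)-3,4-dimethyloxolan-2-one | O1C[C@H](C)[C@H](C)C1=O | intermediate
20 | trimethylsilyl (2S,3R)-4-iodo-2,3-dimethylbutanoate | IC[C@H](C)[C@H](C)C(=O)O[Si](C)(C)C | intermediate
21 | (2S,3R)-4-iodo-2,3-dimethylbutanoic acid | IC[C@H](C)[C@H](C)C(O)=O | intermediate
22 | methyl (2S,3R)-4-iodo-2,3-dimethylbutanoate | IC[C@H](C)[C@H](C)C(=O)OC | intermediate
23 | [(2R,3S)-4-methoxy-2,3-dimethyl-4-oxobutyl]zinc iodide | I[Zn]C[C@H](C)[C@H](C)C(=O)OC | intermediate
24 | methyl (2S,3S)-4-[4-(benzyloxy)-3-methoxyphenyl]-2,3-dimethylbutanoate | COc1cc(C[C@H](C)[C@H](C)C(=O)OC)ccc1OCc1ccccc1 | intermediate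
25 | (2S,3S)-4-[4-(benzyloxy)-3-methoxyphenyl]-2,3-dimethylbutan-1-ol | COc1cc(C[C@H](C)[C@H](C)CO)ccc1OCc1ccccc1 | intermediate
26 | 1-(benzyloxy)-4-[(2S,3S)-4-iodo-2,3-dimethylbutyl]-2-methoxybenzene | COc1cc(C[C@H](C)[C@H](C)CI)ccc1OCc1ccccc1 | intermediate
27 | {(2S,3S)-4-[4-(benzyloxy)-3-methoxyphenyl]-2,3-dimethylbutyl}zinc iodide | COc1cc(C[C@H](C)[C@H](C)C[Zn]I)ccc1OCc1ccccc1 | intermediate
28 | {(1S,2R)-1-[4-(benzyloxy)-3-methoxyphenyl]-2-[4-{(2R,3S)-4-[4-(benzyloxy)-3-methoxyphenyl]-2,3-dimethylbutyl}-2,6-dimethoxyphenoxy]propoxy}(tert-butyl)dimethylsilane | COc1cc(C[C@H](C)[C@H](C)Cc2cc(OC)c(O[C@H](C)[C@@H](O[Si](C)(C)C(C)(C)C)c3ccc(OCc4ccccc4)c(OC)c3)c(OC)c2)ccc1OCc1ccccc1 | intermediate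
29 | (1S,2R)-1-[4-(benzyloxy)-3-methoxyphenyl]-2-[4-{(2R,3S)-4-[4-(benzyloxy)-3-methoxyphenyl]-2,3-dimethylbutyl}-2,6-dimethoxyphenoxy]propan-1-ol | COc1cc(C[C@H](C)[C@H](C)Cc2cc(OC)c(O[C@H](C)[C@@H](O)c3ccc(OCc4ccccc4)c(OC)c3)c(OC)c2)ccc1OCc1ccccc1 | intermediate
30 | (+)-(7''S,8S,8'R,8''R)-4,4''-dihydroxy-3,3',3'',5'-tetramethoxy-4',8''-oxy-8,8'-sesquineolignan-7''-ol | COc1cc(C[C@H](C)[C@H](C)Cc2cc(OC)c(O[C@H](C)[C@@H](O)c3ccc(O)c(OC)c3)c(OC)c2)ccc1O | target

**Step count**

Total: 19 steps. Longest linear sequence: 11 steps (steps 1–8, then 17–19).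

**Steps most likely to fail**

Step 4. The aryl ether oxygen may coordinate tin less well than a benzyl ether oxygen, which would erode anti selectivity or facial control, and any E isomer carried in 5 would add syn adduct. The fallback sets out from phenol 3 and returns to the route at alcohol 11, bypassing steps 1–7. Mitsunobu etherification of 3 with ethyl (S)-lactate (PPh3, diisopropyl azodicarboxylate, THF) should give, with inversion, ethyl (2R)-2-(4-bromo-2,6-dimethoxyphenoxy)propanoate F1. AlMe3 and MeNH(OMe)·HCl in CH2Cl2 convert it into (2R)-2-(4-bromo-2,6-dimethoxyphenoxy)-N-methoxy-N-methylpropanamide F2. Bromide 14 and Mg in THF give [4-(benzyloxy)-3-methoxyphenyl]magnesium bromide F3, which adds once to F2 to give (2R)-1-[4-(benzyloxy)-3-methoxyphenyl]-2-(4-bromo-2,6-dimethoxyphenoxy)propan-1-one F4. Chelation-controlled reduction with Zn(BH4)2 in Et2O at low temperature should then give the erythro alcohol 11, which enters step 8. Here C8'' comes from the chiral pool and C7'' from substrate control, and C9'' is a methyl group from the start.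

Step 17. Zinc insertion or transmetalation of the beta-branched alkyl fragment may be slow, so that protodezincation, beta-hydride elimination or reduction of the electron-rich aryl bromide competes. The fallback sets out from iodide 26 and returns at 28 by a B-alkyl Suzuki–Miyaura coupling. Iodine–lithium exchange with t-BuLi (2 equiv, Et2O, -78 °C) gives {(2R,3S)-4-[4-(benzyloxy)-3-methoxyphenyl]-2,3-dimethylbutyl}lithium F5. This is trapped with 9-methoxy-9-borabicyclo[3.3.1]nonane as lithium 9-{(2R,3S)-4-[4-(benzyloxy)-3-methoxyphenyl]-2,3-dimethylbutyl}-9-methoxy-9-boranuidabicyclo[3.3.1]nonane F6. Without isolation, F6 is coupled with bromide 12 (PdCl2(dppf), aqueous K3PO4, DMF, 25–50 °C) to give 28.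

Step 11. The methanolysis may proceed with insufficient enantioselectivity or in the opposite sense, which would surface after step 17 as a diastereomer that is hard to remove. The fallback sets out from anhydride 16 and returns at lactone 19. The pseudo-enantiomeric catalyst (DHQ)2AQN with MeOH in Et2O at -20 °C gives the antipodal hemiester (2S,3R)-4-methoxy-2,3-dimethyl-4-oxobutanoic acid F7. In F7 the ester, not the acid, is reduced (LiEt3BH, 3 equiv, THF, 0 °C, on the lithium carboxylate). Acidification (2 M HCl) releases (2S,3R)-4-hydroxy-2,3-dimethylbutanoic acid F8, which lactonises to the same lactone 19. Reducing the other carbonyl of the mirror-image hemiester converges on the same enantiomer of the lactone.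

Further compounds
F1 | step 4 | ethyl (2R)-2-(4-bromo-2,6-dimethoxyphenoxy)propanoate | COc1cc(Br)cc(OC)c1O[C@H](C)C(=O)OCC
F2 | step 4 | (2R)-2-(4-bromo-2,6-dimethoxyphenoxy)-N-methoxy-N-methylpropanamide | COc1cc(Br)cc(OC)c1O[C@H](C)C(=O)N(C)OC
F3 | step 4 | [4-(benzyloxy)-3-methoxyphenyl]magnesium bromide | COc1cc([Mg]Br)ccc1OCc1ccccc1
F4 | step 4 | (2R)-1-[4-(benzyloxy)-3-methoxyphenyl]-2-(4-bromo-2,6-dimethoxyphenoxy)propan-1-one | COc1cc(Br)cc(OC)c1O[C@H](C)C(=O)c1ccc(OCc2ccccc2)c(OC)c1
F5 | step 17 | {(2R,3S)-4-[4-(benzyloxy)-3-methoxyphenyl]-2,3-dimethylbutyl}lithium | COc1cc(C[C@H](C)[C@H](C)C[Li])ccc1OCc1ccccc1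
F6 | step 17 | lithium 9-{(2R,3S)-4-[4-(benzyloxy)-3-methoxyphenyl]-2,3-dimethylbutyl}-9-methoxy-9-boranuidabicyclo[3.3.1]nonane | [Li+].COc1cc(C[C@H](C)[C@H](C)C[B-]2(OC)C3CCCC2CCC3)ccc1OCc1ccccc1
F7 | step 11 | (2S,3R)-4-methoxy-2,3-dimethyl-4-oxobutanoic acid | OC(=O)[C@@H](C)[C@@H](C)C(=O)OC
F8 | step 11 | (2S,3R)-4-hydroxy-2,3-dimethylbutanoic acid | OC(=O)[C@@H](C)[C@@H](C)CO
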